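**Strategy**

Ring B is not imported as an aryl unit but grown on a finished chromone. Its C2' and C5' oxygens are para to each other and C4' carries a third, the 4-alkoxyphenol pattern that a Dötz benzannulation writes directly. A terminal alkyne on C2 of the ring A/C chromone (O5 and O7 as benzyl ethers, O6 methylated) reacts with the methoxy(1-methoxyvinyl)carbene complex of Cr(CO)5. One operation forms C5'–C6', C1'–C2' and C2'–C3', closes ring B and places all three of its oxygens, leaving a free C2' phenol. Methylation of that phenol and hydrogenolysis of the benzyl ethers then give tabularin.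

Key step: step 11

Remark: in the SMILES of the chromium compounds each carbonyl ligand is drawn as =C=O on the metal, a formal way of writing the Cr–CO bond. The target has no stereocenter.

**Route**

Step 1
Reactants: 1 methyl 3,5-dihydroxy-4-methoxybenzoate
Product: 2 methyl 3,5-bis(benzyloxy)-4-methoxybenzoate
Conditions: BnBr, K2CO3, DMF, 60 °C
Reagents that add atoms: benzyl bromide, BrCc1ccccc1
Why: Williamson etherification of both phenols; the ester and the C4 methoxyl are untouched.

Step 2
Reactants: 2 methyl 3,5-bis(benzyloxy)-4-methoxybenzoate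
Product: 3 [3,5-bis(benzyloxy)-4-methoxyphenyl]methanol
Conditions: LiAlH4, THF, 0 °C → rt
Reagents that add atoms: none
Why: Hydride reduction of the aryl ester to the benzylic alcohol; aryl benzyl and methyl ethers are inert to LiAlH4.

Step 3
Reactants: 3 [3,5-bis(benzyloxy)-4-methoxyphenyl]methanol
Product: 4 3,5-bis(benzyloxy)-4-methoxybenzaldehyde
Conditions: MnO2 (activated), CH2Cl2, rt
Reagents that add atoms: none
Why: Selective MnO2 oxidation of a benzylic alcohol, which stops cleanly at the aldehyde.

Step 4
Reactants: 4 3,5-bis(benzyloxy)-4-methoxybenzaldehyde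
Product: 6 3,5-bis(benzyloxy)-4-methoxyphenol, via aryl formate 5 (not isolated)
Conditions: mCPBA, CH2Cl2, 0 °C → rt; then K2CO3 (cat.), MeOH, rt
Reagents that add atoms: 3-chloroperoxybenzoic acid, OOC(=O)c1cccc(Cl)c1
Why: Baeyer–Villiger (Dakin-type) oxidation in which the electron-rich trialkoxyaryl group migrates in preference to hydride, followed by methanolysis of the formate in the same flask.

Step 5
Reactants: 6 3,5-bis(benzyloxy)-4-methoxyphenol
Product: 8 1-[2,4-bis(benzyloxy)-6-hydroxy-3-methoxyphenyl]ethanone, via aryl acetate 7 (not isolated)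
Conditions: Ac2O, BF3·OEt2, CH2Cl2, 0 °C → rt; then aq. NaOAc, MeOH, 40 °C
Reagents that add atoms: acetic anhydride, CC(=O)OC(C)=O
Why: O-acetylation and BF3-promoted Fries rearrangement (Friedel–Crafts acylation) should deliver the acetyl group to the only kind of open ortho position (C2 and C6 are equivalent, the para position is blocked), which is activated by two benzyloxy groups so that low temperature suffices and the benzyl ethers are spared.

Step 6
Reactants: 8 1-[2,4-bis(benzyloxy)-6-hydroxy-3-methoxyphenyl]ethanone; 9 diethyl oxalate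
Product: 11 ethyl 5,7-bis(benzyloxy)-6-methoxy-4-oxo-4H-chromene-2-carboxylate, via diketo ester 10 (not isolated)
Conditions: NaOEt, EtOH/THF, 0 → 50 °C; AcOH quench; then p-TsOH·H2O (cat.), EtOH, 60 °C
Reagents that add atoms: none
Why: Claisen condensation of the acetophenone enolate with the oxalate and acid cyclodehydration of the 2-hydroxyaryl diketo ester is the standard chromone-2-carboxylate synthesis, and a catalytic sulfonic acid is mild enough for the benzyl ether next to the carbonyl.

Step 7
Reactants: 11 ethyl 5,7-bis(benzyloxy)-6-methoxy-4-oxo-4H-chromene-2-carboxylate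
Product: 12 5,7-bis(benzyloxy)-2-(hydroxymethyl)-6-methoxychromen-4-one
Conditions: NaBH4, MeOH/THF, 0 °C
Reagents that add atoms: none
Why: Chemoselective borohydride reduction of the ester, which is activated by the adjacent pyranone oxygen and reacts well before the vinylogous ester carbonyl at C4, as is known for chromone-2-carboxylates.

Step 8
Reactants: 12 5,7-bis(benzyloxy)-2-(hydroxymethyl)-6-methoxychromen-4-one
Product: 13 5,7-bis(benzyloxy)-6-methoxy-4-oxo-4H-chromene-2-carbaldehyde
Conditions: Dess–Martin periodinane, CH2Cl2, rt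
Reagents that add atoms: none
Why: Dess–Martin oxidation of the primary alcohol to the aldehyde under near-neutral conditions that leave the chromone and the benzyl ethers alone.

Step 9
Reactants: 13 5,7-bis(benzyloxy)-6-methoxy-4-oxo-4H-chromene-2-carbaldehyde
Product: 14 5,7-bis(benzyloxy)-2-ethynyl-6-methoxychromen-4-one
Conditions: dimethyl (1-diazo-2-oxopropyl)phosphonate, K2CO3, MeOH, 0 °C → rt, short reaction time
Reagents that add atoms: dimethyl (1-diazo-2-oxopropyl)phosphonate, CC(=O)C(=[N+]=[N-])P(=O)(OC)OC
Why: Ohira–Bestmann (Seyferth–Gilbert) homologation, in which the diazomethylphosphonate anion adds to the aldehyde and the diazoalkene loses N2 with a 1,2-hydrogen shift to give the terminal alkyne; low temperature limits methoxide attack on the pyranone.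

Step 10
Reactants: 15 methyl vinyl ether; 16 hexacarbonylchromium Cr(CO)6
Product: 19 pentacarbonyl[methoxy(1-methoxyvinyl)carbene]chromium, via 1-methoxyvinyllithium 17 (not isolated), via lithium acylchromate 18 (not isolated)
Conditions: t-BuLi, THF, −78 → 0 °C; Cr(CO)6, THF, −78 °C → rt; Me3OBF4, CH2Cl2, 0 °C
Reagents that add atoms: trimethyloxonium tetrafluoroborate, C[O+](C)C.F[B-](F)(F)F
Why: Fischer carbene synthesis, in which the α-lithiated enol ether adds to a CO ligand and the acyl chromate is O-methylated by the oxonium salt; the α-substituent on the vinyl group should suppress polymerisation, as in complexes made from α-lithiated cyclic enol ethers.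

Step 11
Reactants: 14 5,7-bis(benzyloxy)-2-ethynyl-6-methoxychromen-4-one; 19 pentacarbonyl[methoxy(1-methoxyvinyl)carbene]chromium
Product: 20 5,7-bis(benzyloxy)-2-(2-hydroxy-4,5-dimethoxyphenyl)-6-methoxychromen-4-one
Conditions: THF (degassed), 50 °C, Ar; then air, rt
Reagents that add atoms: none
Why: Thermal loss of one CO from 19 opens a site for the alkyne, which inserts into the Cr=C bond with its CH terminus bonding to the carbene carbon (C5'–C6'); CO insertion into the resulting vinylcarbene gives a chromium-bound dienylketene (C1'–C2'), and the ketene carbon closes onto the vinyl CH2 terminus (C2'–C3') before tautomerising to the phenol. The closest known reaction type is the Dötz benzannulation of alkenyl(alkoxy)carbene complexes of zerovalent chromium, including α-alkoxyalkenyl ones, with terminal alkynes and conjugated enynes. Ring B, the only ring formed, closes by 6π electrocyclisation of the dienylketene, and no stereocenter is created. The step needs regioselective insertion, and the terminal alkyne secures it because the chromonyl-bearing carbon avoids the carbene carbon and ends next to the CO-derived C2'. It also needs phenol formation rather than cyclopentannulation, which alkenyl carbene complexes in THF favour, while the push–pull C2–C3 alkene of the chromone should not be cyclopropanated at 50 °C. Stirring in air should release any product held as its Cr(CO)3 arene complex without oxidising the hydroquinone monoether.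

Step 12
Reactants: 20 5,7-bis(benzyloxy)-2-(2-hydroxy-4,5-dimethoxyphenyl)-6-methoxychromen-4-one
Product: 21 5,7-bis(benzyloxy)-6-methoxy-2-(2,4,5-trimethoxyphenyl)chromen-4-one
Conditions: MeI, K2CO3, DMF, rt
Reagents that add atoms: iodomethane, CI
Why: Williamson methylation of the only free phenol, the C2' hydroxyl.

Step 13
Reactants: 21 5,7-bis(benzyloxy)-6-methoxy-2-(2,4,5-trimethoxyphenyl)chromen-4-one
Product: 22 tabularin, 5,7-dihydroxy-6-methoxy-2-(2,4,5-trimethoxyphenyl)chromen-4-one
Conditions: H2 (1 atm), 10% Pd/C, EtOAc/MeOH, rt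
Reagents that add atoms: none
Why: Hydrogenolysis of the two aryl benzyl ethers; the methyl ethers and the doubly conjugated C2–C3 double bond of the flavone should not be reduced under these mild conditions.

**Compound list**

1 | methyl 3,5-dihydroxy-4-methoxybenzoate | COC(=O)c1cc(O)c(OC)c(O)c1 | starting material
2 | methyl 3,5-bis(benzyloxy)-4-methoxybenzoate | COC(=O)c1cc(OCc2ccccc2)c(OC)c(OCc2ccccc2)c1 | intermediate
3 | [3,5-bis(benzyloxy)-4-methoxyphenyl]methanol | OCc1cc(OCc2ccccc2)c(OC)c(OCc2ccccc2)c1 | intermediate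
4 | 3,5-bis(benzyloxy)-4-methoxybenzaldehyde | O=Cc1cc(OCc2ccccc2)c(OC)c(OCc2ccccc2)c1 | intermediate
5 | 3,5-bis(benzyloxy)-4-methoxyphenyl formate | O=COc1cc(OCc2ccccc2)c(OC)c(OCc2ccccc2)c1 | intermediate (not isolated)
6 | 3,5-bis(benzyloxy)-4-methoxyphenol | Oc1cc(OCc2ccccc2)c(OC)c(OCc2ccccc2)c1 | intermediate
7 | 3,5-bis(benzyloxy)-4-methoxyphenyl acetate | CC(=O)Oc1cc(OCc2ccccc2)c(OC)c(OCc2ccccc2)c1 | intermediate (not isolated)
8 | 1-[2,4-bis(benzyloxy)-6-hydroxy-3-methoxyphenyl]ethanone | CC(=O)c1c(O)cc(OCc2ccccc2)c(OC)c1OCc1ccccc1 | intermediate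
9 | diethyl oxalate | CCOC(=O)C(=O)OCC | starting material
10 | ethyl 4-[2,4-bis(benzyloxy)-6-hydroxy-3-methoxyphenyl]-2,4-dioxobutanoate | CCOC(=O)C(=O)CC(=O)c1c(O)cc(OCc2ccccc2)c(OC)c1OCc1ccccc1 | intermediate (not isolated)
11 | ethyl 5,7-bis(benzyloxy)-6-methoxy-4-oxo-4H-chromene-2-carboxylate | CCOC(=O)c1cc(=O)c2c(OCc3ccccc3)c(OC)c(OCc3ccccc3)cc2o1 | intermediate
12 | 5,7-bis(benzyloxy)-2-(hydroxymethyl)-6-methoxychromen-4-one | OCc1cc(=O)c2c(OCc3ccccc3)c(OC)c(OCc3ccccc3)cc2o1 | intermediate
13 | 5,7-bis(benzyloxy)-6-methoxy-4-oxo-4H-chromene-2-carbaldehyde | O=Cc1cc(=O)c2c(OCc3ccccc3)c(OC)c(OCc3ccccc3)cc2o1 | intermediate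
14 | 5,7-bis(benzyloxy)-2-ethynyl-6-methoxychromen-4-one | C#Cc1cc(=O)c2c(OCc3ccccc3)c(OC)c(OCc3ccccc3)cc2o1 | intermediate
15 | methyl vinyl ether | C=COC | starting material
16 | hexacarbonylchromium Cr(CO)6 | O=C=[Cr](=C=O)(=C=O)(=C=O)(=C=O)=C=O | starting material
17 | 1-methoxyvinyllithium | [Li]C(=C)OC | intermediate (not isolated)
18 | lithium pentacarbonyl(2-methoxyacryloyl)chromate | [Li+].C=C(OC)C([O-])=[Cr](=C=O)(=C=O)(=C=O)(=C=O)=C=O | intermediate (not isolated)
19 | pentacarbonyl[methoxy(1-methoxyvinyl)carbene]chromium | C=C(OC)C(OC)=[Cr](=C=O)(=C=O)(=C=O)(=C=O)=C=O | intermediate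
20 | 5,7-bis(benzyloxy)-2-(2-hydroxy-4,5-dimethoxyphenyl)-6-methoxychromen-4-one | COc1cc(O)c(-c2cc(=O)c3c(OCc4ccccc4)c(OC)c(OCc4ccccc4)cc3o2)cc1OC | intermediate
21 | 5,7-bis(benzyloxy)-6-methoxy-2-(2,4,5-trimethoxyphenyl)chromen-4-one | COc1cc(OC)c(-c2cc(=O)c3c(OCc4ccccc4)c(OC)c(OCc4ccccc4)cc3o2)cc1OC | intermediate
22 | tabularin, 5,7-dihydroxy-6-methoxy-2-(2,4,5-trimethoxyphenyl)chromen-4-one | COc1cc(OC)c(-c2cc(=O)c3c(O)c(OC)c(O)cc3o2)cc1OC | target

**Step count and risks**

Total step count: 13. Longest linear sequence: 12 steps (steps 1–9 and 11–13, from 1 to 22); the carbene complex 19 is a one-step branch.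

Steps most likely to fail:

1. Step 11. The electron-poor enyne may insert sluggishly, or the vinylcarbene may be diverted into non-phenolic products before CO insertion and ring closure. Fallback: ring B would be brought in preformed. The route is left at acetophenone 8, which is condensed with 2,4,5-trimethoxybenzaldehyde (KOH, EtOH, rt; Claisen–Schmidt condensation) to give the chalcone (E)-1-[2,4-bis(benzyloxy)-6-hydroxy-3-methoxyphenyl]-3-(2,4,5-trimethoxyphenyl)prop-2-en-1-one F1. Oxidative cyclisation of the 2'-hydroxychalcone (I2 cat., DMSO, 120 °C) should then close ring C and rejoin the route at 21, ahead of step 13.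

2. Step 9. Methoxide may add to C2 of the formylchromone or to the enynone product, opening the pyranone ring before or after the homologation. Fallback: the alkyne would be carried in before the chromone is closed, with no basic methanol. The route is left at 8, which is C-acylated as its dianion (LiHMDS, THF, −78 °C) with ethyl 3-[tri(propan-2-yl)silyl]prop-2-ynoate to give 1-[2,4-bis(benzyloxy)-6-hydroxy-3-methoxyphenyl]-5-[tri(propan-2-yl)silyl]pent-4-yne-1,3-dione F2; the bulky silyl group blocks conjugate addition at the alkyne. Acid cyclodehydration (p-TsOH·H2O cat., toluene, 60 °C) should give 5,7-bis(benzyloxy)-6-methoxy-2-{[tri(propan-2-yl)silyl]ethynyl}chromen-4-one F3. Desilylation (Bu4NF buffered with AcOH, THF, 0 °C) rejoins the route at 14.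

3. Step 5. The Lewis acid may strip or migrate a benzyl group during the acyl transfer, most readily the one that ends up next to the new carbonyl. Fallback: the acetyl group would be built without acid. The route is left at phenol 6, which undergoes magnesium-mediated ortho-formylation (MgCl2, Et3N, paraformaldehyde, MeCN, reflux) to give 2,4-bis(benzyloxy)-6-hydroxy-3-methoxybenzaldehyde F4. Addition of MeMgBr (2.5 equiv, THF, 0 °C) should give racemic 3,5-bis(benzyloxy)-2-(1-hydroxyethyl)-4-methoxyphenol F5, and MnO2 oxidation of the benzylic alcohol (CH2Cl2, rt) rejoins the route at 8.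

**Further compounds**

F1 | step 11 | (E)-1-[2,4-bis(benzyloxy)-6-hydroxy-3-methoxyphenyl]-3-(2,4,5-trimethoxyphenyl)prop-2-en-1-one | COc1cc(OC)c(/C=C/C(=O)c2c(O)cc(OCc3ccccc3)c(OC)c2OCc2ccccc2)cc1OC
F2 | step 9 | 1-[2,4-bis(benzyloxy)-6-hydroxy-3-methoxyphenyl]-5-[tri(propan-2-yl)silyl]pent-4-yne-1,3-dione | CC(C)[Si](C#CC(=O)CC(=O)c1c(O)cc(OCc2ccccc2)c(OC)c1OCc1ccccc1)(C(C)C)C(C)C
F3 | step 9 | 5,7-bis(benzyloxy)-6-methoxy-2-{[tri(propan-2-yl)silyl]ethynyl}chromen-4-one | CC(C)[Si](C#Cc1cc(=O)c2c(OCc3ccccc3)c(OC)c(OCc3ccccc3)cc2o1)(C(C)C)C(C)C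
F4 | step 5 | 2,4-bis(benzyloxy)-6-hydroxy-3-methoxybenzaldehyde | O=Cc1c(O)cc(OCc2ccccc2)c(OC)c1OCc1ccccc1
F5 | step 5 | 3,5-bis(benzyloxy)-2-(1-hydroxyethyl)-4-methoxyphenol (racemate) | CC(O)c1c(O)cc(OCc2ccccc2)c(OC)c1OCc1ccccc1
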